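Cuts: the C1'–C2' bond between the side-chain carbinol and the Z-dienyl carbon; the O–C6 bond of the epoxide; the ring B alkene C3=C4; the C3'–C4' σ-bond of the diene; the C1''–C6'' bond of ring A.
Enabling feature: in ring B (7-oxabicyclo[4.1.0]hept-3-ene), the path from alkene CH C3 via carbinol C2, quaternary epoxide carbon C1, epoxide methine C6 and carbinol C5 to alkene carbon C4 is C1→C6 of D-glucose. O2, O3 and O5 sit as in the sugar, the methine is C4 after one inversion, and the side chain replaces H3, so only the C3=C4 link is missing.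
Forward, ring B: diacetone glucose is branched at C3, C6 becomes a 2-(alkoxymethyl)vinyl unit and C1 a vinyl group. Metathesis closes the carbocycle, O3 displaces the O4 mesylate to form the epoxide, and the branch carbon is oxidised to the aldehyde.
Forward, ring A and chain: cationic cyclisation of (R)-6,7-epoxygeranyl acetate, Takai iodide, Negishi coupling with the propyne-derived (Z)-bromoboronate and iodinolysis give the Z,E-dienyl iodide. Its lithium derivative adds to the aldehyde and fluoride ends the route.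
Stereochemistry: ring B C2 and C5 come from glucose, C1 from exo-face dihydroxylation, C6 from SN2 inversion of glucose C4, and C1' from substrate-controlled addition. The ring A carbinol comes from Shi epoxidation, the ring A methine from a chair transition state, and the alkene geometries from Takai olefination and syn-bromoboration.

Key step: step 16

Numbering and abbreviations: ring B precursors carry glucose numbering (C1–C6). C7 is the carbon added to C6 (future CH2OH) and C8 is the branch carbon on C3 (future C1'). NAP = 2-naphthylmethyl, EE = 1-ethoxyethyl, TBDPS = tert-butyldiphenylsilyl, TBS = tert-butyldimethylsilyl, TES = triethylsilyl, DMP = Dess–Martin periodinane.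
Assumption: (tributylstannyl)methanol, 2-(bromomethyl)naphthalene and the D-fructose-derived Shi ketone are taken as commercial. The EE acetal carbon and the anomeric carbon of 15 are inconsequential epimer mixtures and are left undefined in the SMILES.

Step 1
Reactants: 1 1,2:5,6-di-O-isopropylidene-α-D-glucofuranose
Product: 2 1,2:5,6-di-O-isopropylidene-α-D-ribo-hexofuranos-3-ulose
Conditions: DMP, CH2Cl2, rt
Reagents that add atoms: none
Why: Dess–Martin oxidation of the single free secondary alcohol runs under near-neutral conditions, so both acetonides and the flanking centres C2 and C4 are kept.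

Step 2
Reactants: 2 1,2:5,6-di-O-isopropylidene-α-D-ribo-hexofuranos-3-ulose
Product: 3 3-deoxy-1,2:5,6-di-O-isopropylidene-3-C-methylidene-α-D-ribo-hexofuranose
Conditions: Ph3PCH3Br, n-BuLi, THF, 0 °C → rt
Reagents that add atoms: methyltriphenylphosphonium bromide, C[P+](c1ccccc1)(c1ccccc1)c1ccccc1.[Br-]
Why: Wittig methylenation of this strained, electrophilic bicyclic ketone is a standard entry to the 3-C-methylidene sugar, since ylide addition outruns enolisation.

Step 3
Reactants: 3 3-deoxy-1,2:5,6-di-O-isopropylidene-3-C-methylidene-α-D-ribo-hexofuranose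
Product: 4 3-C-(hydroxymethyl)-1,2:5,6-di-O-isopropylidene-α-D-glucofuranose
Conditions: OsO4 (2 mol %), NMO, acetone–H2O, rt
Reagents that add atoms: N-methylmorpholine N-oxide, C[N+]1([O-])CCOCC1; water, O
Why: In this Upjohn dihydroxylation osmium reaches the exocyclic alkene from the convex β-face opposite the 1,2-acetonide, so O3 keeps the D-gluco orientation, C8 takes the place of H3 and the quaternary centre is set.

Step 4
Reactants: 4 3-C-(hydroxymethyl)-1,2:5,6-di-O-isopropylidene-α-D-glucofuranose
Product: 5 3-O-NAP-3-C-(NAP-oxymethyl)-1,2:5,6-di-O-isopropylidene-α-D-glucofuranose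
Conditions: NaH, 2-(bromomethyl)naphthalene, Bu4NI (cat.), DMF, 0 °C → rt
Reagents that add atoms: 2-(bromomethyl)naphthalene, BrCc1ccc2ccccc2c1
Why: Double Williamson etherification covers the primary O8 and the exo-face tertiary O3 with ethers that withstand aqueous acid, ylides and organolithiums and are later removed together by oxidation.

Step 5
Reactants: 5 3-O-NAP-3-C-(NAP-oxymethyl)-1,2:5,6-di-O-isopropylidene-α-D-glucofuranose
Product: 6 3-O-NAP-3-C-(NAP-oxymethyl)-1,2-O-isopropylidene-α-D-glucofuranose (5,6-diol)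
Conditions: AcOH–H2O (7:3), 40 °C
Reagents that add atoms: none
Why: Mild acid hydrolysis cleaves the terminal 5,6-dioxolane well before the ring-fused 1,2-acetonide, and the ether groups at C3 offer no third acetal to compete.

Step 6
Reactants: 6 3-O-NAP-3-C-(NAP-oxymethyl)-1,2-O-isopropylidene-α-D-glucofuranose (5,6-diol)
Product: 7 3-O-NAP-3-C-(NAP-oxymethyl)-1,2-O-isopropylidene-α-D-glucofuranuronic acid (5-OH free)
Conditions: TEMPO (20 mol %), PhI(OAc)2, CH2Cl2–H2O, rt
Reagents that add atoms: water, O
Why: The TEMPO/PhI(OAc)2 oxidation used for uronic acids takes the primary alcohol to the carboxylic acid in the presence of water and leaves the hindered secondary 5-OH alone.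

Step 7
Reactants: 7 3-O-NAP-3-C-(NAP-oxymethyl)-1,2-O-isopropylidene-α-D-glucofuranuronic acid (5-OH free)
Product: 8 N-methoxy-N-methylamide of 7 (Weinreb amide; 5-OH free)
Conditions: MeNH(OMe)·HCl, EDC·HCl, HOBt (cat.), N-methylmorpholine, CH2Cl2, 0 °C → rt
Reagents that add atoms: N,O-dimethylhydroxylamine hydrochloride, CNOC.Cl
Why: In this carbodiimide amidation the amine outcompetes the hindered 5-hydroxyl, and the weak base does not endanger C5.

Step 8
Reactants: 8 N-methoxy-N-methylamide of 7 (Weinreb amide; 5-OH free)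
Product: 9 5-O-TBDPS ether of Weinreb amide 8
Conditions: TBDPSCl, imidazole, DMAP (cat.), DMF, 45 °C
Reagents that add atoms: tert-butyl(chloro)diphenylsilane, CC(C)(C)[Si](Cl)(c1ccccc1)c1ccccc1
Why: Silylation puts on O5 an acid-stable, fluoride-labile group that survives the later acetonide hydrolysis and keeps the sugar in the furanose form.

Step 9
Reactants: 10 (tributylstannyl)methanol
Product: 11 tributyl[(1-ethoxyethoxy)methyl]stannane
Conditions: ethyl vinyl ether, PPTS (cat.), CH2Cl2, rt
Reagents that add atoms: ethyl vinyl ether, C=COCC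
Why: Acid-catalysed addition of the alcohol to the enol ether (acetal protection) gives a hydroxymethyl-anion precursor whose protecting group is lost in aqueous acid.

Step 10
Reactants: 9 5-O-TBDPS ether of Weinreb amide 8; 11 tributyl[(1-ethoxyethoxy)methyl]stannane
Product: 13 C6 ketone 5-O-TBDPS-7-O-EE-3-O-NAP-3-C-(NAP-oxymethyl)-1,2-O-isopropylidene-α-D-gluco-heptofuranos-6-ulose, via (1-ethoxyethoxy)methyllithium 12 (not isolated)
Conditions: 11, n-BuLi, THF, −78 °C; then 9, −78 °C
Reagents that add atoms: none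
Why: Tin–lithium exchange gives the α-alkoxy organolithium, and the Weinreb ketone synthesis stops at the chelated tetrahedral adduct, so C6 gains C7 without over-addition.

Step 11
Reactants: 13 C6 ketone
Product: 14 6-C-methylidene furanose (side chain C5H(OTBDPS)–C6(=CH2)–C7H2OEE on the furanose of 13)
Conditions: Ph3PCH3Br, n-BuLi, THF, −78 → 0 °C
Reagents that add atoms: methyltriphenylphosphonium bromide, C[P+](c1ccccc1)(c1ccccc1)c1ccccc1.[Br-]
Why: In this Wittig methylenation of an activated α,α'-dialkoxy ketone at low temperature, carbonyl addition should be faster than enolisation toward C5.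

Step 12
Reactants: 14 6-C-methylidene furanose
Product: 15 furanose lactol 5-O-TBDPS-3-O-NAP-3-C-(NAP-oxymethyl)-6-deoxy-6-C-methylidene-D-gluco-heptofuranose (O1, O2 and O7 free)
Conditions: TFA–H2O (3:2), 0 °C → rt
Reagents that add atoms: none
Why: Aqueous acid hydrolysis removes the 1,2-acetonide and the EE acetal in one operation while TBDPS and NAP ethers persist, and with O5 blocked only the furanose lactol can form.

Step 13
Reactants: 15 furanose lactol
Product: 16 open-chain 1,7-diene triol CH2=C1H–C2H(OH)–C3(ONAP)(C8H2ONAP)–C4H(OH)–C5H(OTBDPS)–C6(=CH2)–C7H2OH (D-gluco at C2–C5)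
Conditions: Ph3PCH3Br (excess), n-BuLi, THF, −20 °C → rt
Reagents that add atoms: methyltriphenylphosphonium bromide, C[P+](c1ccccc1)(c1ccccc1)c1ccccc1.[Br-]
Why: Wittig methylenation of the lactol through its open hydroxy-aldehyde form turns C1 into the vinyl group and releases the ring oxygen as O4–H, while the lithium 2-alkoxide formed first guards C2 against deprotonation.

Step 14
Reactants: 16 open-chain 1,7-diene triol
Product: 17 2,7-bis-O-TBS ether of 16 (O4–H free)
Conditions: TBSCl, imidazole, DMAP (cat.), DMF, rt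
Reagents that add atoms: tert-butyl(chloro)dimethylsilane, CC(C)(C)[Si](C)(C)Cl
Why: Under sterically controlled silylation the primary allylic O7 and the vinyl-flanked O2 react, whereas O4, wedged between the quaternary C3 and the OTBDPS-bearing C5, should stay free.

Step 15
Reactants: 17 2,7-bis-O-TBS ether of 16
Product: 18 metathesis precursor, the O4 mesylate of 17
Conditions: MsCl, Et3N, CH2Cl2, 0 °C → rt
Reagents that add atoms: methanesulfonyl chloride, CS(=O)(=O)Cl
Why: Mesylation through the small electrophile sulfene reaches even this crowded secondary alcohol and leaves the C4 configuration unchanged.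

Step 16
Reactants: 18 metathesis precursor (O4 mesylate)
Product: 19 cyclohexene mesylate (ring C1–C6 with C1=C6; 2-OTBS, 3-ONAP, 3-CH2ONAP, 4-OMs, 5-OTBDPS, 6-CH2OTBS; O2, O4 and O5 on one face, O3 on the other)
Conditions: Hoveyda–Grubbs II (10 mol %), toluene (2 mM), 80 °C, Ar sparge
Reagents that add atoms: none
Why: In this ring-closing olefin metathesis the ruthenium carbene first exchanges with the monosubstituted C1 vinyl group, the new alkylidene adds to the 1,1-disubstituted C6 alkene through a ruthenacyclobutane, and cycloreversion releases the ring while the methylidene carrier gives off ethene. The closest known reaction type is the closure of sugar-derived 1,7-dienes to valienol- and gabosine-type carbasugars with second-generation catalysts. One ring forms, the six-membered carbocycle C1–C6, closed by joining the inner sp2 carbons of a 1,7-octadiene so that C1=C6 becomes the endocyclic trisubstituted alkene. No stereocentre is created, and C2–C5 pass unchanged from 18 into 19. The step needs cyclisation to win over dimerisation and alkene migration, which high dilution, ethene removal, the gem-disubstituent effect of quaternary C3 and the reluctance of the hindered 1,1-disubstituted alkene to homodimerise should secure. Mesylate, silyl ethers and NAP ethers are inert to the catalyst.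

Step 17
Reactants: 19 cyclohexene mesylate
Product: 20 diol mesylate (O3–H and O8–H free)
Conditions: DDQ, CH2Cl2–pH 7 buffer (10:1), 0 °C → rt
Reagents that add atoms: none
Why: Oxidative cleavage of the naphthylmethyl ethers by DDQ (hydride abstraction, then hydrolysis of the oxocarbenium ion) frees O3 and O8 together and spares the mesylate, the silyl ethers and the ring alkene.

Step 18
Reactants: 20 diol mesylate
Product: 21 epoxy alcohol (7-oxabicyclo[4.1.0]hept-3-ene with 1-CH2OH, 2-OTBS, 4-CH2OTBS, 5-OTBDPS; epoxide trans to both silyloxy groups)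
Conditions: K2CO3, MeOH, 0 °C → rt
Reagents that add atoms: none
Why: In this intramolecular Williamson reaction (3-exo-tet SN2), O3 lies trans to the mesylate, reaches the diaxial antiperiplanar arrangement in the half-chair and displaces it with inversion at C4, far faster than the four-membered closure open to O8.

Step 19
Reactants: 21 epoxy alcohol
Product: 22 epoxy aldehyde (C8 as CHO on the quaternary epoxide carbon)
Conditions: DMP, CH2Cl2, 0 °C → rt
Reagents that add atoms: none
Why: Dess–Martin oxidation handles the neopentyl-type primary alcohol under mild conditions, and the aldehyde has no α-hydrogen to lose.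

Step 20
Reactants: 23 geranyl acetate
Product: 24 (R)-6,7-epoxygeranyl acetate, (2E)-5-[(2R)-3,3-dimethyloxiran-2-yl]-3-methylpent-2-en-1-yl acetate
Conditions: D-fructose-derived Shi ketone (30 mol %), Oxone, K2CO3, Bu4NHSO4 (cat.), MeCN–DMM / aq. Na2B4O7–Na2EDTA, 0 °C
Reagents that add atoms: potassium peroxymonosulfate (Oxone), [K+].[O-]S(=O)(=O)OO
Why: In the Shi epoxidation the chiral dioxirane attacks the electron-rich 6,7-alkene rather than the acetate-deactivated 2,3-alkene, and its spiro transition state delivers oxygen to the face that gives the (R)-epoxide.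

Step 21
Reactants: 24 (R)-6,7-epoxygeranyl acetate
Product: 25 [(1S,5R)-5-hydroxy-2,6,6-trimethylcyclohex-2-en-1-yl]methyl acetate
Conditions: ZrCl4 (0.5 equiv), CH2Cl2, −20 °C
Reagents that add atoms: none
Why: In this Lewis-acid-induced epoxide-opening cation–olefin cyclisation the E-alkene attacks the tertiary epoxide terminus through a chair that places the retained C–O bond and CH2OAc equatorial (cis), which sets the ring methine, and proton loss from the ring CH2 gives the endocyclic alkene.

Step 22
Reactants: 25 [(1S,5R)-5-hydroxy-2,6,6-trimethylcyclohex-2-en-1-yl]methyl acetate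
Product: 26 [(1S,5R)-2,6,6-trimethyl-5-(triethylsilyloxy)cyclohex-2-en-1-yl]methyl acetate
Conditions: TESCl, imidazole, DMF, rt
Reagents that add atoms: chlorotriethylsilane, CC[Si](Cl)(CC)CC
Why: The smaller TES group is chosen for this silylation because a silyl ether next to the gem-dimethyl carbon must still leave under mild fluoride at the end.

Step 23
Reactants: 26 [(1S,5R)-2,6,6-trimethyl-5-(triethylsilyloxy)cyclohex-2-en-1-yl]methyl acetate
Product: 27 [(1S,5R)-2,6,6-trimethyl-5-(triethylsilyloxy)cyclohex-2-en-1-yl]methanol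
Conditions: K2CO3 (cat.), MeOH, rt
Reagents that add atoms: none
Why: Base-catalysed transesterification removes the primary acetate and leaves the hindered secondary TES ether in place.

Step 24
Reactants: 27 [(1S,5R)-2,6,6-trimethyl-5-(triethylsilyloxy)cyclohex-2-en-1-yl]methanol
Product: 28 (1S,5R)-2,6,6-trimethyl-5-(triethylsilyloxy)cyclohex-2-ene-1-carbaldehyde
Conditions: DMP, CH2Cl2, 0 °C
Reagents that add atoms: none
Why: Dess–Martin oxidation is base-free, so the β,γ-unsaturated aldehyde should neither epimerise nor slip into conjugation.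

Step 25
Reactants: 28 (1S,5R)-2,6,6-trimethyl-5-(triethylsilyloxy)cyclohex-2-ene-1-carbaldehyde
Product: 29 (E)-vinyl iodide (1S,5R)-1-[(E)-2-iodoethenyl]-2,6,6-trimethyl-5-(triethylsilyloxy)cyclohex-2-ene
Conditions: CrCl2, CHI3, THF, 0 °C → rt
Reagents that add atoms: iodoform, IC(I)I
Why: The Takai olefination is non-basic, tolerates α-branched epimerisable aldehydes and gives the E-iodoalkene through anti elimination from the gem-dichromium adduct.

Step 26
Reactants: 30 propyne
Product: 32 2-[(Z)-2-bromoprop-1-en-1-yl]-4,4,5,5-tetramethyl-1,3,2-dioxaborolane, via (Z)-2-bromoprop-1-enyldibromoborane 31 (not isolated)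
Conditions: BBr3, CH2Cl2, −78 °C; then pinacol, −78 °C → rt
Reagents that add atoms: boron tribromide, BrB(Br)Br; pinacol, CC(C)(O)C(C)(C)O
Why: Syn-bromoboration of the terminal alkyne places boron on C1 and bromine on C2 on the same side, and immediate esterification with pinacol freezes the Z geometry.

Step 27
Reactants: 29 (E)-vinyl iodide; 32 2-[(Z)-2-bromoprop-1-en-1-yl]-4,4,5,5-tetramethyl-1,3,2-dioxaborolane
Product: 35 (1Z,3E)-dienyl pinacolboronate (Bpin on C1 cis to the C3=C4 vinyl unit; methyl on C2; ring A on C4), via alkenyllithium 33 (not isolated), via alkenylzinc bromide 34 (not isolated)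
Conditions: 29, t-BuLi, Et2O, −78 °C; ZnBr2, THF, −78 → 0 °C; then 32, PdCl2(DPEphos) (2 mol %), THF, rt
Reagents that add atoms: none
Why: Negishi coupling takes place at the C–Br bond with retention at both alkenyl partners, and the pinacolboronate is inert to organozinc reagents, so the boron ends up cis to the new alkenyl group.

Step 28
Reactants: 35 (1Z,3E)-dienyl pinacolboronate
Product: 36 (1Z,3E)-1-iodo-2-methyl-4-[(1S,5R)-2,6,6-trimethyl-5-(triethylsilyloxy)cyclohex-2-en-1-yl]buta-1,3-diene
Conditions: NaOH (aq), then I2, THF, 0 °C, dark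
Reagents that add atoms: iodine, II
Why: Iodinolysis (iododeboronation) of the hydroxide-activated alkenylboronate replaces boron by iodine with retention of the alkene geometry.

Step 29
Reactants: 36 (1Z,3E)-dienyl iodide; 22 epoxy aldehyde
Product: 38 fully silylated target with free (S)-C1' carbinol, via dienyllithium 37 (not isolated)
Conditions: 36, t-BuLi, Et2O, −78 °C; then 22, −78 °C
Reagents that add atoms: none
Why: Iodine–lithium exchange keeps the Z geometry and is followed by 1,2-addition to the non-enolisable aldehyde; in the rotamer with C=O turned outward (lithium-bridged to the epoxide oxygen) and H over the ring, the C2 silyl ether shields one face, so attack over the epoxide C–H flank should set the (S)-carbinol, the anti epoxy alcohol.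

Step 30
Reactants: 38 fully silylated target
Product: 39 target CNP0389279.1
Conditions: TBAF, AcOH (1:1), THF, 0 °C → rt
Reagents that add atoms: none
Why: Buffered fluoride desilylation removes the two TBS groups, the TBDPS group and the TES group without the free alkoxide that would trigger Payne migration and without the acid that would ionise the dienylic carbinol.

Compound list
1 | 1,2:5,6-di-O-isopropylidene-α-D-glucofuranose | CC1(C)OC[C@@H](O1)[C@H]2O[C@@H]3OC(C)(C)O[C@@H]3[C@H]2O | starting material
2 | 1,2:5,6-di-O-isopropylidene-α-D-ribo-hexofuranos-3-ulose | CC1(C)OC[C@@H](O1)[C@H]2O[C@@H]3OC(C)(C)O[C@@H]3C2=O | intermediate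
3 | 3-deoxy-1,2:5,6-di-O-isopropylidene-3-C-methylidene-α-D-ribo-hexofuranose | CC1(C)OC[C@@H](O1)[C@H]2O[C@@H]3OC(C)(C)O[C@@H]3C2=C | intermediate
4 | 3-C-(hydroxymethyl)-1,2:5,6-di-O-isopropylidene-α-D-glucofuranose | CC1(C)OC[C@@H](O1)[C@H]2O[C@@H]3OC(C)(C)O[C@@H]3[C@@]2(CO)O | intermediate
5 | 3-O-NAP-3-C-(NAP-oxymethyl)-1,2:5,6-di-O-isopropylidene-α-D-glucofuranose | CC1(C)OC[C@@H](O1)[C@H]2O[C@@H]3OC(C)(C)O[C@@H]3[C@@]2(COCc4ccc5ccccc5c4)OCc4ccc5ccccc5c4 | intermediate
6 | 3-O-NAP-3-C-(NAP-oxymethyl)-1,2-O-isopropylidene-α-D-glucofuranose (5,6-diol) | OC[C@@H](O)[C@H]1O[C@@H]2OC(C)(C)O[C@@H]2[C@@]1(COCc3ccc4ccccc4c3)OCc3ccc4ccccc4c3 | intermediate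
7 | 3-O-NAP-3-C-(NAP-oxymethyl)-1,2-O-isopropylidene-α-D-glucofuranuronic acid | OC(=O)[C@@H](O)[C@H]1O[C@@H]2OC(C)(C)O[C@@H]2[C@@]1(COCc3ccc4ccccc4c3)OCc3ccc4ccccc4c3 | intermediate
8 | N-methoxy-N-methylamide of 7 | CON(C)C(=O)[C@@H](O)[C@H]1O[C@@H]2OC(C)(C)O[C@@H]2[C@@]1(COCc3ccc4ccccc4c3)OCc3ccc4ccccc4c3 | intermediate
9 | 5-O-TBDPS ether of 8 | CON(C)C(=O)[C@@H](O[Si](c1ccccc1)(c1ccccc1)C(C)(C)C)[C@H]1O[C@@H]2OC(C)(C)O[C@@H]2[C@@]1(COCc3ccc4ccccc4c3)OCc3ccc4ccccc4c3 | intermediate
10 | (tributylstannyl)methanol | OC[Sn](CCCC)(CCCC)CCCC | starting material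
11 | tributyl[(1-ethoxyethoxy)methyl]stannane | CCOC(C)OC[Sn](CCCC)(CCCC)CCCC | intermediate
12 | (1-ethoxyethoxy)methyllithium | [Li]COC(C)OCC | intermediate
13 | C6 ketone, 5-O-TBDPS-7-O-EE-3-O-NAP-3-C-(NAP-oxymethyl)-1,2-O-isopropylidene-α-D-gluco-heptofuranos-6-ulose | CCOC(C)OCC(=O)[C@@H](O[Si](c1ccccc1)(c1ccccc1)C(C)(C)C)[C@H]1O[C@@H]2OC(C)(C)O[C@@H]2[C@@]1(COCc3ccc4ccccc4c3)OCc3ccc4ccccc4c3 | intermediate
14 | 6-C-methylidene furanose | CCOC(C)OCC(=C)[C@@H](O[Si](c1ccccc1)(c1ccccc1)C(C)(C)C)[C@H]1O[C@@H]2OC(C)(C)O[C@@H]2[C@@]1(COCc3ccc4ccccc4c3)OCc3ccc4ccccc4c3 | intermediate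
15 | furanose lactol (O1, O2, O7 free; α/β) | OCC(=C)[C@@H](O[Si](c1ccccc1)(c1ccccc1)C(C)(C)C)[C@H]1OC(O)[C@H](O)[C@@]1(COCc2ccc3ccccc3c2)OCc2ccc3ccccc3c2 | intermediate
16 | open-chain 1,7-diene triol (O2, O4, O7 free) | C=C[C@H](O)[C@@](COCc1ccc2ccccc2c1)(OCc1ccc2ccccc2c1)[C@H](O)[C@H](O[Si](c1ccccc1)(c1ccccc1)C(C)(C)C)C(=C)CO | intermediate
17 | 2,7-bis-O-TBS diene, O4–H free | C=C[C@H](O[Si](C)(C)C(C)(C)C)[C@@](COCc1ccc2ccccc2c1)(OCc1ccc2ccccc2c1)[C@H](O)[C@H](O[Si](c1ccccc1)(c1ccccc1)C(C)(C)C)C(=C)CO[Si](C)(C)C(C)(C)C | intermediate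
18 | metathesis precursor, 3-C-branched D-gluco diene O4 mesylate | C=C[C@H](O[Si](C)(C)C(C)(C)C)[C@@](COCc1ccc2ccccc2c1)(OCc1ccc2ccccc2c1)[C@H](OS(C)(=O)=O)[C@H](O[Si](c1ccccc1)(c1ccccc1)C(C)(C)C)C(=C)CO[Si](C)(C)C(C)(C)C | intermediate
19 | cyclohexene mesylate | C(OCc1ccc2ccccc2c1)[C@]1(OCc2ccc3ccccc3c2)[C@H](OS(C)(=O)=O)[C@H](O[Si](c2ccccc2)(c2ccccc2)C(C)(C)C)C(CO[Si](C)(C)C(C)(C)C)=C[C@@H]1O[Si](C)(C)C(C)(C)C | intermediate
20 | diol mesylate | OC[C@]1(O)[C@H](OS(C)(=O)=O)[C@H](O[Si](c2ccccc2)(c2ccccc2)C(C)(C)C)C(CO[Si](C)(C)C(C)(C)C)=C[C@@H]1O[Si](C)(C)C(C)(C)C | intermediate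
21 | epoxy alcohol | OC[C@]12O[C@H]1[C@H](O[Si](c3ccccc3)(c3ccccc3)C(C)(C)C)C(CO[Si](C)(C)C(C)(C)C)=C[C@@H]2O[Si](C)(C)C(C)(C)C | intermediate
22 | epoxy aldehyde | O=C[C@]12O[C@H]1[C@H](O[Si](c3ccccc3)(c3ccccc3)C(C)(C)C)C(CO[Si](C)(C)C(C)(C)C)=C[C@@H]2O[Si](C)(C)C(C)(C)C | intermediate
23 | geranyl acetate | CC(C)=CCC/C(C)=C/COC(C)=O | starting material
24 | (R)-6,7-epoxygeranyl acetate | CC1(C)O[C@@H]1CC/C(C)=C/COC(C)=O | intermediate
25 | [(1S,5R)-5-hydroxy-2,6,6-trimethylcyclohex-2-en-1-yl]methyl acetate | CC1=CC[C@@H](O)C(C)(C)[C@H]1COC(C)=O | intermediate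
26 | [(1S,5R)-2,6,6-trimethyl-5-(triethylsilyloxy)cyclohex-2-en-1-yl]methyl acetate | CC1=CC[C@@H](O[Si](CC)(CC)CC)C(C)(C)[C@H]1COC(C)=O | intermediate
27 | [(1S,5R)-2,6,6-trimethyl-5-(triethylsilyloxy)cyclohex-2-en-1-yl]methanol | CC1=CC[C@@H](O[Si](CC)(CC)CC)C(C)(C)[C@H]1CO | intermediate
28 | (1S,5R)-2,6,6-trimethyl-5-(triethylsilyloxy)cyclohex-2-ene-1-carbaldehyde | CC1=CC[C@@H](O[Si](CC)(CC)CC)C(C)(C)[C@H]1C=O | intermediate
29 | (1S,5R)-1-[(E)-2-iodoethenyl]-2,6,6-trimethyl-5-(triethylsilyloxy)cyclohex-2-ene | CC1=CC[C@@H](O[Si](CC)(CC)CC)C(C)(C)[C@H]1/C=C/I | intermediate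
30 | propyne | CC#C | starting material
31 | (Z)-2-bromoprop-1-enyldibromoborane | C/C(Br)=C/B(Br)Br | intermediate
32 | 2-[(Z)-2-bromoprop-1-en-1-yl]-4,4,5,5-tetramethyl-1,3,2-dioxaborolane | C/C(Br)=C/B1OC(C)(C)C(C)(C)O1 | intermediate
33 | (E)-alkenyllithium from 29 | CC1=CC[C@@H](O[Si](CC)(CC)CC)C(C)(C)[C@H]1/C=C/[Li] | intermediate
34 | (E)-alkenylzinc bromide | CC1=CC[C@@H](O[Si](CC)(CC)CC)C(C)(C)[C@H]1/C=C/[Zn]Br | intermediate
35 | (1Z,3E)-dienyl pinacolboronate | CC1=CC[C@@H](O[Si](CC)(CC)CC)C(C)(C)[C@H]1/C=C/C(C)=C\B2OC(C)(C)C(C)(C)O2 | intermediate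
36 | (1Z,3E)-dienyl iodide | CC1=CC[C@@H](O[Si](CC)(CC)CC)C(C)(C)[C@H]1/C=C/C(C)=C\I | intermediate
37 | (1Z,3E)-dienyllithium | CC1=CC[C@@H](O[Si](CC)(CC)CC)C(C)(C)[C@H]1/C=C/C(C)=C\[Li] | intermediate
38 | fully silylated target, (S)-C1' carbinol free | CC1=CC[C@@H](O[Si](CC)(CC)CC)C(C)(C)[C@H]1/C=C/C(C)=C\[C@H](O)[C@]12O[C@H]1[C@H](O[Si](c3ccccc3)(c3ccccc3)C(C)(C)C)C(CO[Si](C)(C)C(C)(C)C)=C[C@@H]2O[Si](C)(C)C(C)(C)C | intermediate
39 | CNP0389279.1, (1R,2S,5R,6S)-1-{(1S,2Z,4E)-1-hydroxy-5-[(1S,5R)-5-hydroxy-2,6,6-trimethylcyclohex-2-en-1-yl]-3-methylpenta-2,4-dien-1-yl}-4-(hydroxymethyl)-7-oxabicyclo[4.1.0]hept-3-ene-2,5-diol | CC1=CC[C@@H](O)C(C)(C)[C@H]1/C=C/C(C)=C\[C@H](O)[C@]12O[C@H]1[C@H](O)C(CO)=C[C@@H]2O | target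

Total step count: 30.
Longest linear sequence: 20 steps from 1 (steps 1–8, 10–19, 29, 30). The ring A branch from 23 counts 10 steps (20–25, 27–30). Steps 9 and 26 are one-step side branches.

Steps most likely to fail

Step 16. The catalyst must load on a vinyl group next to a silyl ether and a quaternary carbon. It must then reach a 1,1-disubstituted alkene flanked by OTBDPS, so catalyst decay, alkene migration or dimerisation may overtake ring closure. The fallback sets out from 16 and runs the metathesis before silylation and mesylation. The free allylic hydroxyls at C2 and C7 lower the steric load at both alkenes, and allylic hydroxyls are known to accelerate ruthenium metathesis. This gives the cyclohexene triol F1. TBSCl and imidazole then silylate O7 and O2 to the bis-TBS cyclohexenol F2, in which O4 stays buried between C3 and C5. MsCl and Et3N convert F2 into 19, where the route is rejoined.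

Step 29. Facial selectivity at the aldehyde may be poor, because the outward and inward rotamers of a formyl group differ little in size and lead to opposite carbinols. The fallback sets out from 22 and 36 and accepts the addition as a mixture of 38 and its C1' epimer F3. Both are oxidised with DMP to the Z,E-dienone F4, and the centre is then set by reduction instead of by C–C bond formation. In the ketone the large dienyl group must point away from the ring, which fixes the rotamer, and the C2 silyl ether shields one carbonyl face. Under Luche conditions (NaBH4, CeCl3, MeOH, −78 °C) hydride should therefore enter over the epoxide C–H flank in a 1,2-sense. The route is rejoined at 38.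

Step 13. The strongly basic ylide generates alkoxides at O4 and O7 next to the O5 silyl ether. Silyl migration, deprotonation at C2 or β-elimination of the O3 ether may therefore erode the methylenation. The fallback sets out from 15 and replaces the ylide by a carbonyl addition followed by an acid-induced elimination. Excess Me3SiCH2MgCl adds to the open form of the lactol through less migration-prone magnesium alkoxides and gives the β-hydroxysilane F5, whose C1 epimers are of no consequence. Peterson elimination with BF3·OEt2 in CH2Cl2 at 0 °C then gives the vinyl group. The route is rejoined at 16.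

Further compounds
F1 | step 16 | cyclohexene triol (O2, O4, O7 free; 3-ONAP, 3-CH2ONAP, 5-OTBDPS) | C(OCc1ccc2ccccc2c1)[C@]1(OCc2ccc3ccccc3c2)[C@H](O)[C@H](O[Si](c2ccccc2)(c2ccccc2)C(C)(C)C)C(CO)=C[C@@H]1O
F2 | step 16 | bis-TBS cyclohexenol (O4–H free) | C(OCc1ccc2ccccc2c1)[C@]1(OCc2ccc3ccccc3c2)[C@H](O)[C@H](O[Si](c2ccccc2)(c2ccccc2)C(C)(C)C)C(CO[Si](C)(C)C(C)(C)C)=C[C@@H]1O[Si](C)(C)C(C)(C)C
F3 | step 29 | (R)-C1' epimer of 38 | CC1=CC[C@@H](O[Si](CC)(CC)CC)C(C)(C)[C@H]1/C=C/C(C)=C\[C@@H](O)[C@]12O[C@H]1[C@H](O[Si](c3ccccc3)(c3ccccc3)C(C)(C)C)C(CO[Si](C)(C)C(C)(C)C)=C[C@@H]2O[Si](C)(C)C(C)(C)C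
F4 | step 29 | Z,E-dienone (C1' ketone) | CC1=CC[C@@H](O[Si](CC)(CC)CC)C(C)(C)[C@H]1/C=C/C(C)=C\C(=O)[C@]12O[C@H]1[C@H](O[Si](c3ccccc3)(c3ccccc3)C(C)(C)C)C(CO[Si](C)(C)C(C)(C)C)=C[C@@H]2O[Si](C)(C)C(C)(C)C
F5 | step 13 | β-hydroxysilane tetraol (C1 epimers) | C[Si](C)(C)CC(O)[C@H](O)[C@@](COCc1ccc2ccccc2c1)(OCc1ccc2ccccc2c1)[C@H](O)[C@H](O[Si](c1ccccc1)(c1ccccc1)C(C)(C)C)C(=C)CO
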